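With one Q per G, the elm flask could not have slowed as it did. From 3.00 d to 4.00 d G gained 5 percentage points, with D at 56 % and, on that count, 0.490 equiv of Q still free. From 1.25 d to 2.08 d it had gained 14 points, with less D.

| flask | D | Q | remark | time |
|---|---|---|---|---|
| elm | 20 mM (fed, over 3.0 d) | 0.93 equiv | run made earlier |  |
| south-east | 20 mM (fed, over 3.0 d) | 1.30 equiv |  | 4.0 d |
| south | 20 mM (fed, over 3.0 d) | 2.00 equiv |  | 4.0 d |
| north | 20 mM (fed, over 3.0 d) | 2.90 equiv |  | 4.0 d |

elm run (percent of the D charged)

| time / d | D / % | G / % |
|---|---|---|
| 0.625 | 16 | 4 |
| 1.25 | 28 | 16 |
| 2.08 | 40 | 30 |
| 2.50 | 49 | 34 |
| 3.00 | 61 | 39 |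
| 4.00 | 56 | 44 |

(each reading ± 1.5 percentage points)

- percentages count the whole charge, also what has not yet gone in

- part of the D that has reacted at the end, south-east
- part of the D that has reacted at the end, south
- part of the D that has reacted at the end, north
- what raising the equivalents of Q from its lowest to its highest value here does to the part of the D that has reacted (changes below 5 percentage points count as none) (it falls / it rises / no change)

So I froze one number. Elm's charge of Q over its last G gave 2.11, the Q price of a G: equivalents of Q lost per G formed. It is a reading, and G was still creeping, so I took it as about 2. One Q reacts, and a second goes unseen.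

Then I climbed the ladder of times. The first rung is the unseen loss. I could not separate it from G, so I let it keep pace with G. On the second rung I counted free [Q] as charge minus price times G. The elm stretch from 1.25 d to 2.08 d then read a rate coefficient of 1.12 /d. At south-east's charge of Q, that makes the half-life of D 0.477 d, shorter than the feed of 3.0 d. The last rung comes as free [Q] falls: the half-life stretches and G stalls near charge over price.

My stall levels were therefore 61.5 % for south-east, where Q is the limiting reagent, 94.6 % for south and 137 % for north, where D limits instead.

The forecast gave 54 %, 67 % and 77 %, and for the part reacted as Q goes up: it rises, with the words “More Q gives more conversion, but less than proportionally”. We parted at south, where my stall level stood higher than its number.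

    Q + J ⇌ X, settled at all times (K = 1.60 × 10⁵ /M)
    D + Q → J + G (k = 0.0369 /M/min)

The flasks gave 59.9 % in south-east, 81.1 % in south and 94.0 % in north; for the part reacted as Q goes up: it rises, a change of 34 points from lowest to highest Q. South-east held 11.9 mM of X beside 12.0 mM of G at 4.00 d, so the second Q stood in X. South-east's stall level of 61.5 % lay just above its result. The same flask with 0.520 equiv of Q has a stall level of 24.6 % at that price, and it reached 25.7 % at 4.00 d.

The numbers in the tables come from a simulation with constants of no real substance; scatter was added.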